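Readings and results were computed for an exercise; scatter was added.

In a one-step world each J lost would stand as Q, yet Friday's closed flask at 25.0 h holds 45.2% of its J and 5.7% as Q.

| flask | J | D | E | remark | time |
|---|---|---|---|---|---|
| Friday's | 10 mM | 20 mM | 0.20 mM | run made earlier |  |
| Monday's | 10 mM | 20 mM | 0.13 mM | run made earlier |  |
| Thursday's | 10 mM | 20 mM | 0.30 mM | run made earlier |  |
| delta | 10 mM | 20.0 mM | 0.200 mM | a single well-mixed tank run continuously and read at steady state, 25 h in it on average |  |
| eta | 10 mM | 20.0 mM (fed, over 12.5 h) | 0.200 mM | all but D at the start; D goes in evenly over 12.5 h, the run ends at 25 h | 25 h |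
| beta | 10 mM (fed, over 12.5 h) | 20.0 mM | 0.200 mM | all but J at the start; J goes in evenly over 12.5 h, the run ends at 25 h | 25 h |
| theta | 10 mM | 20.0 mM | 0.200 mM | a closed flask charged with all of it at once and left for 25 h | 25 h |

| run | time / h | Q / % | J / % |
|---|---|---|---|
| Friday's | 4.00 | 2.2 | 84.7 |
| Friday's | 8.00 | 3.3 | 73.4 |
| Friday's | 12.0 | 3.8 | 63.9 |
| Friday's | 15.0 | 4.7 | 58.6 |
| Friday's | 20.0 | 5.7 | 51.7 |
| Friday's | 25.0 | 5.7 | 45.2 |
| Monday's | 1.33 | 1.0 | 95.0 |
| Monday's | 2.00 | 0.9 | 91.6 |
| Monday's | 3.00 | 1.3 | 88.0 |
| Monday's | 5.00 | 2.0 | 81.8 |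
| Monday's | 10.0 | 3.9 | 68.0 |
| Monday's | 15.0 | 4.6 | 59.3 |
| Thursday's | 1.00 | 0.9 | 95.7 |
| Thursday's | 3.00 | 1.4 | 88.0 |
| Thursday's | 5.00 | 1.8 | 81.5 |
| Thursday's | 8.00 | 3.7 | 73.2 |
| Thursday's | 12.0 | 4.5 | 64.4 |
| Thursday's | 15.0 | 5.3 | 59.2 |

(standard deviation of a reading: 0.3 percentage points)

- the stated concentrations are those of everything mixed, before any reaction; amounts are the same in each set-up
- the numbers in the tables scatter with a standard deviation of 0.3 percentage points
- the feed brings no volume worth counting
- the earlier runs were made in a closed, stirred flask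

* the set-up with the highest amount of Q at the outlet or at the end, in percent of the J put in ("none" if the first two lie within 2 percentage points) (delta / eta / beta / theta / none)
* amount of Q at the outlet or at the end, in percent of the J put in, delta
* amount of Q at the outlet or at the end, in percent of the J put in, eta
* amount of Q at the outlet or at the end, in percent of the J put in, beta
* amount of Q at the outlet or at the end, in percent of the J put in, theta

In the first instants the flask says little: Monday's reading at 1.33 h shows 1.0% of Q against 5.00% of J lost, and that Q carries a scatter of 0.3 percentage points. The middle is clearer. At 15.0 h Monday's and Thursday's flasks hold 59.3% and 59.2% of their J, although E goes from 0.13 mM to 0.30 mM. Pooled with Friday's reading at that time, Q is 11.9% of the J lost, and this part of the J lost that stands as Q, the Q share or selectivity, is the number to carry.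

At the end something is about to matter: between 20.0 h and 25.0 h Friday's flask loses J worth 0.772% of Q by this share, but Q reads 5.7% and then 5.7%, so Q may be leaving.

At this share, two recipes part in Q by the margin of 2 points when their losses of J part by 17 points. Theta is Friday's recipe, so its reckoned Q is 6.52%, above the reading of 5.7%, and the reckoning here calls no winner unless a rival's loss of J stands that far from theta's.

The forecast says none, with 4.7% for delta, 5.5% for eta, 5.3% for beta and 6% for theta, a lower theta than the reckoning here, and it holds that “Q stays about 11–12% of J consumed at all conversions”.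

The flasks give 4.10% for delta, 5.11% for eta, 5.08% for beta and 5.72% for theta, so the answer is none: theta leads and stands above eta, the next, by 0.61 points.

    D + G → Z (k = 14.0 L mol⁻¹ h⁻¹)
    J + D → Q (k = 0.270 L mol⁻¹ h⁻¹)
    J + D → G (k = 1.90 L mol⁻¹ h⁻¹)
    Q ⇌ X (K = 1.50, k = 0.0120 h⁻¹)
    E + G → L (k = 3.10 L mol⁻¹ h⁻¹)

In theta the half-life of Q by its forward step to X alone, the way back not counted, is 58 h, longer than the 18 h of J by J + D to G alone, the others as charged, and at 25.0 h X stands at 1.05% beside Q at 5.72%, together 12.4% of the J lost in theta, beside the carried share of 11.9%. Theta left until 96.0 h has lost 83.7% of its J, which by the share makes 9.94%, and there Q stands at 5.83% and X at 4.58%, together 10.4%.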